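The choice for the next flask is whether to stop at 10 min or leave it until 15 min, with starting material and partner charged equal at 0.10 M. It hangs on how much of the charge sits in open intermediate on its way to target.

| flask | starting material | partner | capture agent | remark | time |
|---|---|---|---|---|---|
| oak | 0.050 M | 0.10 M | 2 mM | run made earlier |  |
| birch | 0.075 M | 0.10 M | 2 mM | run made earlier |  |
| ash | 0.10 M | 0.050 M | 2 mM | run made earlier |  |
| theta | 0.10 M | 0.100 M | 2.00 mM |  | 10 min |
| beta | 0.10 M | 0.100 M | 2.00 mM |  | 15 min |

| run | time / min | target / % | open intermediate / % | trapped intermediate / % | starting material / % |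
|---|---|---|---|---|---|
| oak | 2.50 | 15.9 | 3.4 | 0.6 | 79.3 |
| oak | 5.00 | 32.1 | 5.3 | 0 | 62.4 |
| oak | 8.00 | 48.1 | 3.8 | 0.1 | 47.4 |
| oak | 10.0 | 56.7 | 3.2 | 0 | 39.9 |
| oak | 12.0 | 64.3 | 2.8 | 0.1 | 32.4 |
| birch | 2.50 | 15.5 | 4.3 | 0.2 | 79.9 |
| birch | 5.00 | 31.6 | 4.3 | 0 | 63.4 |
| birch | 8.00 | 47.9 | 4.4 | 0.1 | 48.5 |
| birch | 10.0 | 56.0 | 4.2 | 0.3 | 39.7 |
| birch | 12.0 | 63.3 | 3.5 | 0 | 32.8 |
| ash | 2.50 | 11.1 | 8.7 | 0 | 79.6 |
| ash | 5.00 | 24.5 | 12.5 | 0 | 62.4 |
| ash | 8.00 | 36.7 | 15.1 | 0.2 | 47.8 |
| ash | 10.0 | 42.0 | 18.1 | 0.4 | 39.6 |
| ash | 12.0 | 45.9 | 20.6 | 0.6 | 33.2 |

(readings scatter by 0.5 percentage points)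

- a reading or a percentage of target counts all its forms, free or not

- which of these there is most of at the end, counted by the starting material in it, theta (starting material / trapped intermediate / open intermediate / target)
- which of these there is most of at the end, counted by the starting material in it, beta (starting material / trapped intermediate / open intermediate / target)
- amount of the one of these that there is most of at the end, in percent of the starting material charged, theta
- amount of the one of these that there is most of at the end, in percent of the starting material charged, beta

At 10.0 min the oak, birch and ash runs read 39.9 %, 39.7 % and 39.6 % of starting material whatever the charges, so its loss reads as first order, with k = 0.0923 /min.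

The ash run gives the drain of open intermediate. Around 10.0 min, target climbs by 9.2 percentage points in 4.00 min, open intermediate reads 18.1 %, and partner, reckoned as charge minus target, stands at 8.00 mM. That makes the drain constant c = 15.9 /M/min.

In the new flask c times the partner charge starts at 1.59 /min, far faster than k, which makes the loss of starting material the rate-limiting step, so the share H of open intermediate can be frozen where making equals drain. Let A be the share of starting material left and C the equal charge. Partner used one for one then stands at the share A + H, so kA = cC(A + H)H, or H(A + H) = wA. Here w = 0.0581 is the hold-up number, the feed constant over the drain constant times the charge.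

At 10 min this gives A = 39.7 %, H = 5.14 % and target 55.1 %. At 15 min it gives A = 25.0 %, H = 4.87 % and target 70.1 %, the largest share. Trapped intermediate, 0.6 % in the last ash reading, stays out of this balance. H goes from 5.14 % to 4.87 %, so the extra time turns into 15 points of target, and the flask is left on.

The forecast names target at 55.3 % for theta and target at 69.8 % for beta, against the 55.1 % and 70.1 % above, and it too takes it that “partner is used one-for-one with target”.

The flask gives target at 54.8 % for theta, with 5.33 % open intermediate, and target at 69.8 % for beta, with 4.97 %.

    crystals ⇌ target, rate k1*(cs1 - [target]) while solid is left; crystals form when [target] > cs1 (solubility = 4.60 mM, k = 0.780 /min)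
    starting material → open intermediate (k = 0.0920 /min)
    open intermediate + capture agent → trapped intermediate (k = 0.270 /M/min)
    partner + open intermediate → target (k = 18.0 /M/min)
    partner + target ⇌ idle adduct, settled at all times (K = 15.0 /M)

Of the 69.8 % of target in beta, counted in percent of the starting material charged, 57.7 % stands as crystals and 3.48 % as idle adduct, and at 15.0 min open intermediate is made 0.968 times as fast as it is used. The neighbouring flask is beta read at 4.0 min. The same reckoning, with the same w, gives A = 69.1 %, H = 5.39 % and target 25.5 %. In that neighbouring flask, open intermediate stands at 5.37 %, target at 25.4 %, and starting material, the largest share, at 69.2 %.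

(All runs are calculated with made-up constants; the scatter is artificial.)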